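**Plan**

- Retrosynthetic cuts: first the ester C(=O)–O bond between the naphthalene-2-carboxylic acid and the secondary hydroxyl of (R)-danshensu; then both ring-B bonds C1–C8a and C4–C4a of the naphthalene, with a CO2 bridge restored across C1/C4; last the pyrone into an aryl methyl ketone and dimethyl acetylenedicarboxylate.
- Enabling feature: ring A carries identical oxygens on C6 and C7, so the aryne spanning C4a–C8a is symmetric. C1–C4 of ring B (H on C1, ester on C2, H on C3, catechol ring on C4) map onto C3–C6 of a 6-aryl-2-pyrone-4-carboxylate, which fixes the 1,3 relation of ester and aryl before the ring exists.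
- Forward order: the pyrone ring is made first (enamine addition to the alkyne diester, hydrolysis, enol-lactonisation). Ring B then closes in aromatic form by aryne [4+2] and retro-[4+2] loss of CO2. Ring A and the pendant catechol ring are bought as benzene rings, and the danshensu chain is joined last by O-acylation.
- Protecting groups: every phenol is a benzyl ether from the outset and the danshensu acid a benzyl ester, so no exchange is needed and seven benzyl groups leave in one final hydrogenolysis.
- Stereochemistry: the single (R) stereocentre is bought with danshensu; it is acylated on oxygen with retention and is never a reacting centre.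

Key step: step 5

Assumption: 3',4'-bis(benzyloxy)acetophenone, 3,4-bis(benzyloxy)phenol and (R)-danshensu (free acid) are taken as catalogue compounds; the benzyl-protected silylaryl triflate is not, and is made in steps 3 and 4.

**Route**

Step 1
Reactants: 1 3',4'-bis(benzyloxy)acetophenone; 2 pyrrolidine
Product: 3 1-{1-[3,4-bis(benzyloxy)phenyl]ethenyl}pyrrolidine
Conditions: pyrrolidine (6 equiv), TiCl4 (0.55 equiv), toluene, 0 °C → rt; filter under Ar, concentrate, strip excess amine; used crude
Reagents that add atoms: none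
Why: TiCl4-mediated ketone–secondary amine condensation (White–Weingarten enamine synthesis), in which TiCl4 binds the water irreversibly and so drives the sluggish condensation of the electron-rich aryl ketone; the excess amine buffers the Lewis acid so the benzyl ethers are safe, and a methyl ketone can give only the terminal enamine.

Step 2
Reactants: 3 1-{1-[3,4-bis(benzyloxy)phenyl]ethenyl}pyrrolidine; 4 dimethyl acetylenedicarboxylate
Product: 7 methyl 6-[3,4-bis(benzyloxy)phenyl]-2-oxo-2H-pyran-4-carboxylate, via dimethyl 2-{2-[3,4-bis(benzyloxy)phenyl]-2-(pyrrolidin-1-yl)ethenyl}but-2-enedioate 5 (not isolated), via dimethyl 2-{2-[3,4-bis(benzyloxy)phenyl]-2-oxoethyl}but-2-enedioate 6 (not isolated)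
Conditions: 4 (1.05 equiv), MeOH, 0 °C → rt; then 2 M aq HCl–THF, rt → 50 °C; then TsOH·H2O (10 mol%), toluene, 80 °C
Reagents that add atoms: water, O
Why: Enamine conjugate addition to an acetylenic diester in a protic solvent (methanol protonates the zwitterion to the open-chain aminodiene 5 and suppresses [2+2] closure), followed by enamine hydrolysis and acid-catalysed enol-lactonisation onto the cis ester; both geometric isomers of 6 should converge on 7 because the γ-keto diester equilibrates through its alkylidene-succinate tautomer and only the lactonising isomer is drained.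

Step 3
Reactants: 8 3,4-bis(benzyloxy)phenol
Product: 9 4,5-bis(benzyloxy)-2-bromophenol
Conditions: NBS (1.0 equiv), CH2Cl2, −20 → 0 °C
Reagents that add atoms: N-bromosuccinimide, O=C1CCC(=O)N1Br
Why: Electrophilic aromatic bromination of an activated phenol; the position ortho to OH and para to the 3-benzyloxy group is the most activated and least hindered, the same selectivity that gives 2-bromo-4,5-dimethoxyphenol from 3,4-dimethoxyphenol.

Step 4
Reactants: 9 4,5-bis(benzyloxy)-2-bromophenol
Product: 12 4,5-bis(benzyloxy)-2-(trimethylsilyl)phenyl trifluoromethanesulfonate, via [4,5-bis(benzyloxy)-2-bromophenoxy]trimethylsilane 10 (not isolated), via lithium 4,5-bis(benzyloxy)-2-(trimethylsilyl)phenoxide 11 (not isolated)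
Conditions: HMDS, THF, 65 °C, then concentrate; n-BuLi (1.1 equiv), THF, −78 °C; Tf2O (1.2 equiv), −78 °C → rt
Reagents that add atoms: hexamethyldisilazane, C[Si](C)(C)N[Si](C)(C)C; trifluoromethanesulfonic anhydride, O=S(=O)(OS(=O)(=O)C(F)(F)F)C(F)(F)F
Why: Standard one-pot route to Kobayashi aryne precursors (O-silylation, bromine–lithium exchange, anionic 1,3 O→C silyl shift by retro-Brook rearrangement, O-triflation of the phenoxide); halogen–metal exchange at −78 °C is much faster than benzylic deprotonation of the ethers.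

Step 5
Reactants: 12 4,5-bis(benzyloxy)-2-(trimethylsilyl)phenyl trifluoromethanesulfonate; 7 methyl 6-[3,4-bis(benzyloxy)phenyl]-2-oxo-2H-pyran-4-carboxylate
Product: 15 methyl 6,7-bis(benzyloxy)-4-[3,4-bis(benzyloxy)phenyl]naphthalene-2-carboxylate, via 4,5-bis(benzyloxy)benzyne 13 (not isolated), via methyl 6,7-bis(benzyloxy)-1-[3,4-bis(benzyloxy)phenyl]-10-oxo-1,4-dihydro-1,4-(epoxymethano)naphthalene-3-carboxylate 14 (not isolated)
Conditions: CsF (3 equiv), MeCN–toluene 1:1, rt, 12 (1.5 equiv) added slowly to 7; then 80 °C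
Reagents that add atoms: none
Why: Fluoride attacks silicon of 12 and 1,2-elimination of triflate releases the symmetric aryne 13, which adds suprafacially across C3 and C6 of the s-cis-locked pyrone diene of 7 in a concerted [4+2] to give the bridged lactone 14 (bridge oxygen on C1, carbonyl on C4). 14 should lose CO2 by retro-[4+2] on mild warming because extrusion makes the new ring aromatic; the closest known reaction type is the Diels–Alder/decarboxylation of arynes with 2-pyrone carboxylates (for example methyl coumalate with benzyne) to 2-naphthoates. Ring B closes by intermolecular [4+2] cycloaddition that forms C1–C8a and C4–C4a, then by cycloreversion of the lactone bridge. No stereocentre is created in 15, since the two bridgehead centres of racemic 14 are erased on aromatisation. No regioselectivity is needed because the aryne is symmetric, so either orientation gives the same 2-naphthoate with the 1,3 ester/aryl relation set in the pyrone. The chemoselectivity needed is capture of the aryne by the pyrone rather than by fluoride, solvent or the pendant electron-rich ring; the locked cisoid diene, a high standing concentration of 7 and slow release of the aryne from sparingly soluble CsF secure it.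

Step 6
Reactants: 15 methyl 6,7-bis(benzyloxy)-4-[3,4-bis(benzyloxy)phenyl]naphthalene-2-carboxylate
Product: 16 6,7-bis(benzyloxy)-4-[3,4-bis(benzyloxy)phenyl]naphthalene-2-carboxylic acid
Conditions: LiOH·H2O (4 equiv), THF–MeOH–H2O, 50 °C; then 1 M HCl
Reagents that add atoms: lithium hydroxide, [Li+].[OH-]
Why: Saponification of an unhindered methyl naphthoate (acyl–oxygen ester hydrolysis); aryl benzyl ethers are inert to hydroxide.

Step 7
Reactants: 17 (R)-danshensu, (2R)-3-(3,4-dihydroxyphenyl)-2-hydroxypropanoic acid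
Product: 18 benzyl (2R)-3-[3,4-bis(benzyloxy)phenyl]-2-hydroxypropanoate
Conditions: BnBr (3.3 equiv), K2CO3 (3.5 equiv), DMF, rt, under Ar
Reagents that add atoms: benzyl bromide, BrCc1ccccc1
Why: Williamson ether synthesis and carboxylate O-alkylation under carbonate, which ionises only the carboxylic acid and the two phenols, so the secondary alcohol should stay free; no bond to the stereocentre is involved.

Step 8
Reactants: 16 6,7-bis(benzyloxy)-4-[3,4-bis(benzyloxy)phenyl]naphthalene-2-carboxylic acid; 18 benzyl (2R)-3-[3,4-bis(benzyloxy)phenyl]-2-hydroxypropanoate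
Product: 19 benzyl (2R)-3-[3,4-bis(benzyloxy)phenyl]-2-({6,7-bis(benzyloxy)-4-[3,4-bis(benzyloxy)phenyl]naphthalene-2-carbonyl}oxy)propanoate
Conditions: DCC (1.2 equiv), DMAP (0.2 equiv), CH2Cl2, 0 °C → rt
Reagents that add atoms: none
Why: Steglich esterification (carbodiimide activation, DMAP acyl transfer); acylation occurs on the hydroxyl oxygen with retention because the C–O bond of the stereocentre is not broken, and catalytic DMAP at or below rt should not epimerise the α-acyloxy ester.

Step 9
Reactants: 19 benzyl (2R)-3-[3,4-bis(benzyloxy)phenyl]-2-({6,7-bis(benzyloxy)-4-[3,4-bis(benzyloxy)phenyl]naphthalene-2-carbonyl}oxy)propanoate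
Product: 20 Eritrichin, (2R)-2-{[4-(3,4-dihydroxyphenyl)-6,7-dihydroxynaphthalene-2-carbonyl]oxy}-3-(3,4-dihydroxyphenyl)propanoic acid
Conditions: H2 (1 atm), 10% Pd/C, THF–MeOH, rt; filter and concentrate under Ar
Reagents that add atoms: none
Why: Catalytic hydrogenolysis of six aryl benzyl ethers and one benzyl ester; the alkyl C–O bond of the naphthoate is homobenzylic and should be retained, the naphthalene is not reduced at 1 atm, and the stereocentre is untouched.

**Compound list**

1 | 3',4'-bis(benzyloxy)acetophenone | CC(=O)c1ccc(OCc2ccccc2)c(OCc2ccccc2)c1 | starting material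
2 | pyrrolidine | C1CCNC1 | starting material
3 | 1-{1-[3,4-bis(benzyloxy)phenyl]ethenyl}pyrrolidine | C=C(N1CCCC1)c1ccc(OCc2ccccc2)c(OCc2ccccc2)c1 | intermediate
4 | dimethyl acetylenedicarboxylate | COC(=O)C#CC(=O)OC | starting material
5 | dimethyl 2-{2-[3,4-bis(benzyloxy)phenyl]-2-(pyrrolidin-1-yl)ethenyl}but-2-enedioate (mixture of geometric isomers) | COC(=O)C=C(C=C(N1CCCC1)c1ccc(OCc2ccccc2)c(OCc2ccccc2)c1)C(=O)OC | intermediate
6 | dimethyl 2-{2-[3,4-bis(benzyloxy)phenyl]-2-oxoethyl}but-2-enedioate (mixture of geometric isomers) | COC(=O)C=C(CC(=O)c1ccc(OCc2ccccc2)c(OCc2ccccc2)c1)C(=O)OC | intermediate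
7 | methyl 6-[3,4-bis(benzyloxy)phenyl]-2-oxo-2H-pyran-4-carboxylate | COC(=O)C1=CC(=O)OC(=C1)c1ccc(OCc2ccccc2)c(OCc2ccccc2)c1 | intermediate
8 | 3,4-bis(benzyloxy)phenol | Oc1ccc(OCc2ccccc2)c(OCc2ccccc2)c1 | starting material
9 | 4,5-bis(benzyloxy)-2-bromophenol | Oc1cc(OCc2ccccc2)c(OCc2ccccc2)cc1Br | intermediate
10 | [4,5-bis(benzyloxy)-2-bromophenoxy]trimethylsilane | C[Si](C)(C)Oc1cc(OCc2ccccc2)c(OCc2ccccc2)cc1Br | intermediate
11 | lithium 4,5-bis(benzyloxy)-2-(trimethylsilyl)phenoxide | [Li+].[O-]c1cc(OCc2ccccc2)c(OCc2ccccc2)cc1[Si](C)(C)C | intermediate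
12 | 4,5-bis(benzyloxy)-2-(trimethylsilyl)phenyl trifluoromethanesulfonate | C[Si](C)(C)c1cc(OCc2ccccc2)c(OCc2ccccc2)cc1OS(=O)(=O)C(F)(F)F | intermediate
13 | 4,5-bis(benzyloxy)benzyne (1,2-didehydro-4,5-bis(benzyloxy)benzene) | C1#CC=C(OCc2ccccc2)C(OCc2ccccc2)=C1 | intermediate
14 | methyl 6,7-bis(benzyloxy)-1-[3,4-bis(benzyloxy)phenyl]-10-oxo-1,4-dihydro-1,4-(epoxymethano)naphthalene-3-carboxylate (racemic bridged lactone; bridge O on C1, C=O on C4) | COC(=O)C1=CC2(c3ccc(OCc4ccccc4)c(OCc4ccccc4)c3)OC(=O)C1c1cc(OCc3ccccc3)c(OCc3ccccc3)cc12 | intermediate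
15 | methyl 6,7-bis(benzyloxy)-4-[3,4-bis(benzyloxy)phenyl]naphthalene-2-carboxylate | COC(=O)c1cc(-c2ccc(OCc3ccccc3)c(OCc3ccccc3)c2)c2cc(OCc3ccccc3)c(OCc3ccccc3)cc2c1 | intermediate
16 | 6,7-bis(benzyloxy)-4-[3,4-bis(benzyloxy)phenyl]naphthalene-2-carboxylic acid | OC(=O)c1cc(-c2ccc(OCc3ccccc3)c(OCc3ccccc3)c2)c2cc(OCc3ccccc3)c(OCc3ccccc3)cc2c1 | intermediate
17 | (R)-danshensu, (2R)-3-(3,4-dihydroxyphenyl)-2-hydroxypropanoic acid | O[C@H](Cc1ccc(O)c(O)c1)C(=O)O | starting material
18 | benzyl (2R)-3-[3,4-bis(benzyloxy)phenyl]-2-hydroxypropanoate | O[C@H](Cc1ccc(OCc2ccccc2)c(OCc2ccccc2)c1)C(=O)OCc1ccccc1 | intermediate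
19 | benzyl (2R)-3-[3,4-bis(benzyloxy)phenyl]-2-({6,7-bis(benzyloxy)-4-[3,4-bis(benzyloxy)phenyl]naphthalene-2-carbonyl}oxy)propanoate | O=C(O[C@H](Cc1ccc(OCc2ccccc2)c(OCc2ccccc2)c1)C(=O)OCc1ccccc1)c1cc(-c2ccc(OCc3ccccc3)c(OCc3ccccc3)c2)c2cc(OCc3ccccc3)c(OCc3ccccc3)cc2c1 | intermediate
20 | Eritrichin, (2R)-2-{[4-(3,4-dihydroxyphenyl)-6,7-dihydroxynaphthalene-2-carbonyl]oxy}-3-(3,4-dihydroxyphenyl)propanoic acid | O=C(O[C@H](Cc1ccc(O)c(O)c1)C(=O)O)c1cc(-c2ccc(O)c(O)c2)c2cc(O)c(O)cc2c1 | target

**Step count and risks**

Total steps: 9. Longest linear sequence: 6 (steps 1, 2, 5, 6, 8, 9; the branch through steps 3, 4, 5, 6, 8, 9 is equally long).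

Steps most likely to fail:

Step 2. The zwitterion from enamine and alkyne may close to a cyclobutene and ring-open to the branched aminodiene instead of being protonated, or the C4 methyl ester may be hydrolysed during lactonisation. The fallback replaces conjugate addition by olefination and sets out from 1. Riley oxidation (SeO2, dioxane–water, reflux) should give 2-[3,4-bis(benzyloxy)phenyl]-2-oxoacetaldehyde F1. Wittig reaction of F1 with dimethyl 2-(triphenylphosphoranylidene)succinate F2, prepared from triphenylphosphine and dimethyl maleate, should give dimethyl (E)-2-{2-[3,4-bis(benzyloxy)phenyl]-2-oxoethylidene}succinate F3, a tautomer of 6. TsOH in toluene at 80 °C should equilibrate F3 through its dienol and lactonise it, coming back to the route at 7.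

Step 5. The aryne may be consumed by fluoride, solvent or further aryne before it meets the ester-deactivated pyrone diene. The fallback keeps the aryne and the same two ring-B bonds but changes the diene to a far more reactive furan and the bridge loss from CO2 extrusion to reductive deoxygenation; it sets out from 12. Aryne 13, released with CsF as before, is trapped by methyl 5-[3,4-bis(benzyloxy)phenyl]furan-3-carboxylate F4, which comes from Suzuki coupling of purchased methyl 5-bromofuran-3-carboxylate with 3,4-bis(benzyloxy)phenylboronic acid. The cycloadduct methyl 6,7-bis(benzyloxy)-1-[3,4-bis(benzyloxy)phenyl]-1,4-dihydro-1,4-epoxynaphthalene-3-carboxylate F5 is then deoxygenated and aromatised with low-valent titanium (TiCl4, Zn, THF, reflux), coming back to the route at 15.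

Step 4. Benzylic metalation of the ethers or incomplete O→C silyl migration may compete with the exchange/retro-Brook sequence, so the silyl triflate would be contaminated with desilylated triflate. The fallback buys the aryne precursor and pays with a protecting-group exchange; it sets out from 7. Purchased 4,5-dimethoxy-2-(trimethylsilyl)phenyl triflate with CsF (MeCN–toluene) should give 4,5-dimethoxybenzyne F6, which adds to 7 to give the bridged lactone methyl 1-[3,4-bis(benzyloxy)phenyl]-6,7-dimethoxy-10-oxo-1,4-dihydro-1,4-(epoxymethano)naphthalene-3-carboxylate F7 and, after loss of CO2, methyl 4-[3,4-bis(benzyloxy)phenyl]-6,7-dimethoxynaphthalene-2-carboxylate F8. BBr3 (excess, CH2Cl2, −78 °C → rt, MeOH quench) should cleave both methyl and both benzyl ethers to methyl 4-(3,4-dihydroxyphenyl)-6,7-dihydroxynaphthalene-2-carboxylate F9. Benzylation of the four phenols (BnBr, K2CO3, DMF) comes back to the route at 15.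

**Further compounds**

F1 | step 2 | 2-[3,4-bis(benzyloxy)phenyl]-2-oxoacetaldehyde | O=CC(=O)c1ccc(OCc2ccccc2)c(OCc2ccccc2)c1
F2 | step 2 | dimethyl 2-(triphenylphosphoranylidene)succinate | COC(=O)CC(C(=O)OC)=P(c1ccccc1)(c1ccccc1)c1ccccc1
F3 | step 2 | dimethyl (E)-2-{2-[3,4-bis(benzyloxy)phenyl]-2-oxoethylidene}succinate | COC(=O)C/C(C(=O)OC)=C\C(=O)c1ccc(OCc2ccccc2)c(OCc2ccccc2)c1
F4 | step 5 | methyl 5-[3,4-bis(benzyloxy)phenyl]furan-3-carboxylate | COC(=O)c1coc(-c2ccc(OCc3ccccc3)c(OCc3ccccc3)c2)c1
F5 | step 5 | methyl 6,7-bis(benzyloxy)-1-[3,4-bis(benzyloxy)phenyl]-1,4-dihydro-1,4-epoxynaphthalene-3-carboxylate (racemic) | COC(=O)C1=CC2(c3ccc(OCc4ccccc4)c(OCc4ccccc4)c3)OC1c1cc(OCc3ccccc3)c(OCc3ccccc3)cc12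
F6 | step 4 | 4,5-dimethoxybenzyne | COC1=CC#CC=C1OC
F7 | step 4 | methyl 1-[3,4-bis(benzyloxy)phenyl]-6,7-dimethoxy-10-oxo-1,4-dihydro-1,4-(epoxymethano)naphthalene-3-carboxylate (racemic) | COC(=O)C1=CC2(c3ccc(OCc4ccccc4)c(OCc4ccccc4)c3)OC(=O)C1c1cc(OC)c(OC)cc12
F8 | step 4 | methyl 4-[3,4-bis(benzyloxy)phenyl]-6,7-dimethoxynaphthalene-2-carboxylate | COC(=O)c1cc(-c2ccc(OCc3ccccc3)c(OCc3ccccc3)c2)c2cc(OC)c(OC)cc2c1
F9 | step 4 | methyl 4-(3,4-dihydroxyphenyl)-6,7-dihydroxynaphthalene-2-carboxylate | COC(=O)c1cc(-c2ccc(O)c(O)c2)c2cc(O)c(O)cc2c1
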